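**Plan**
- Retrosynthesis: both C–Br bonds go back, each with inversion, to a trans-1,3-diol, and the exocyclic methylene to an α-methylenated ketone. This exposes the ring segment C(=CH2)–CHBr–CH2 as an acetone unit.
- The ring is then cut at the CH2–CHBr bond on the gem-dimethyl side and at the bond from the methylene-bearing carbon to the side-chain methine. This is a [3+3] disconnection into an acetone α,α′-dianion equivalent (a β-ketophosphonate) and a 2,2-dimethyl-3-oxo-aldehyde that already carries the side chain.
- Enabling feature: the quaternary CMe2 ring carbon lies between the two ring carbons that act as electrophiles (the CHBr carbon next to it and the side-chain methine). The 1,3-keto-aldehyde therefore cannot enolise between its carbonyls, and its two carbonyls are sharply differentiated.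
- Forward: (S)-linalool supplies the side chain, its carbinol centre and the ring methine carbon (as an aldehyde). An isobutyraldehyde enol silane adds CMe2–CHO. A one-pot aldol / Horner–Wadsworth–Emmons / dehydration sequence closes the six-membered ring as a cross-conjugated dienone.
- Stereochemistry: the side-chain carbinol is bought. The ring CH–O next to CMe2 is set by Cu-catalysed asymmetric conjugate borylation. It relays to the methine (hydride delivered anti to it) and to the allylic carbinol (hydroxyl-directed reduction). Both bromides then arise by inversion.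

Key step: step 5

Assumption: (S)-(+)-linalool is bought in high enantiomeric purity, and in step 6 whichever enantiomer of the Josiphos-type ligand gives the (5S)-boronate is used.

**Step 1**
Reactants: 1 (S)-(+)-linalool
Product: 2 (3S)-3,7-dimethyl-3-(triethylsilyloxy)octa-1,6-diene
Conditions: TESOTf, 2,6-lutidine, CH2Cl2, −78 → 0 °C
Reagents that add atoms: triethylsilyl trifluoromethanesulfonate, CC[Si](CC)(CC)OS(=O)(=O)C(F)(F)F
Why: Silylation of a tertiary allylic alcohol with a silyl triflate and a hindered base leaves the stereocentre untouched and keeps the hydroxyl out of the later enolate, oxidation and bromination chemistry.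

**Step 2**
Reactants: 2 (3S)-3,7-dimethyl-3-(triethylsilyloxy)octa-1,6-diene
Product: 4 (4S)-4-methyl-4-(triethylsilyloxy)hex-5-enal, via ozonide 3 (not isolated)
Conditions: O3 (1.0 equiv, Sudan Red 7B end point), CH2Cl2, −78 °C; then PPh3, −78 °C → rt
Reagents that add atoms: ozone, [O-][O+]=O
Why: Ozonolysis with reductive work-up should cleave only the electron-rich trisubstituted alkene, which reacts much faster than the monosubstituted vinyl group next to the silyloxy-bearing carbon.

**Step 3**
Reactants: 4 (4S)-4-methyl-4-(triethylsilyloxy)hex-5-enal; 5 2-methyl-1-(trimethylsilyloxy)prop-1-ene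
Product: 7 (6S)-3-hydroxy-2,2,6-trimethyl-6-(triethylsilyloxy)oct-7-enal (both C3 epimers), via silyl aldolate 6 (not isolated)
Conditions: Sc(OTf)3 (5 mol %), CH2Cl2, −78 °C; then aq. citric acid, THF, 0 °C
Reagents that add atoms: 2-methyl-1-(trimethylsilyloxy)prop-1-ene (5), CC(C)=CO[Si](C)(C)C
Why: A Lewis-acid-catalysed Mukaiyama aldol addition of the isobutyraldehyde enol silane builds the quaternary gem-dimethyl carbon and a new aldehyde at once; the carbinol centre forms without control, which is harmless because it is oxidised in step 4.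

**Step 4**
Reactants: 7 (6S)-3-hydroxy-2,2,6-trimethyl-6-(triethylsilyloxy)oct-7-enal
Product: 8 (6S)-2,2,6-trimethyl-3-oxo-6-(triethylsilyloxy)oct-7-enal
Conditions: Dess–Martin periodinane, pyridine, CH2Cl2, 0 °C → rt
Reagents that add atoms: none
Why: Dess–Martin oxidation of the secondary alcohol under non-basic conditions spares the aldehyde, the alkene and the silyl ether, and both carbinol epimers converge on one keto-aldehyde that cannot enolise between its carbonyls.

**Step 5**
Reactants: 8 (6S)-2,2,6-trimethyl-3-oxo-6-(triethylsilyloxy)oct-7-enal; 9 dimethyl (2-oxopropyl)phosphonate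
Product: 13 4,4-dimethyl-3-[(3S)-3-methyl-3-(triethylsilyloxy)pent-4-en-1-yl]cyclohexa-2,5-dien-1-one, via aldol adduct 10 (not isolated), via hydroxy enone 11 (not isolated), via mesylate 12 (not isolated)
Conditions: 9, NaH, then n-BuLi, THF, 0 °C; 8, −78 °C; AcOH (1 equiv), −78 → 60 °C; then MsCl, Et3N, 0 °C → rt
Reagents that add atoms: dimethyl (2-oxopropyl)phosphonate (9), CC(=O)CP(=O)(OC)OC
Why: The γ-carbon of the phosphonate dianion (the non-stabilised, more reactive carbanion) adds to the aldehyde of 8; one equivalent of acid then protonates only the alkoxide, the surviving phosphonate-stabilised carbanion olefinates the ketone intramolecularly (Horner–Wadsworth–Emmons), and mesylation with E1cB loss of the carbinol oxygen gives the cross-conjugated dienone. The closest known reactions are the γ-selective aldol addition of β-ketophosphonate dianions and the intramolecular HWE cyclohexenone annulation of keto-phosphonates. The six-membered ring closes in the olefination by a 6-(enolendo)-exo-trig attack of the phosphonate carbanion on the ketone carbonyl. No stereocentre is meant to survive: the aldol carbinol forms without control and is erased on purpose, so that this ring carbon can be set by catalysis in step 6, independently of the remote side-chain centre. The step needs chemoselectivity (aldehyde before ketone, secured by the α-quaternary, neopentyl ketone and the non-enolisable aldehyde), regiochemical fidelity (only the phosphorus-bearing carbon can form the C=C bond to the ketone carbon, so the ketone's own α-methylene cannot compete) and the right order of events (the single bond to the aldehyde carbon forms first, so no E-enone arises that could not cyclise).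

**Step 6**
Reactants: 13 4,4-dimethyl-3-[(3S)-3-methyl-3-(triethylsilyloxy)pent-4-en-1-yl]cyclohexa-2,5-dien-1-one
Product: 15 (5S)-5-hydroxy-4,4-dimethyl-3-[(3S)-3-methyl-3-(triethylsilyloxy)pent-4-en-1-yl]cyclohex-2-en-1-one, via boronate 14 (not isolated)
Conditions: CuCl (3 mol %), NaOt-Bu (6 mol %), 1-[2-(diphenylphosphino)ferrocenyl]ethyldicyclohexylphosphine (4 mol %, the Josiphos enantiomer that delivers 14), B2pin2, MeOH, THF, rt; then NaBO3·4H2O, THF/H2O, rt
Reagents that add atoms: sodium perborate, [Na+].[O-]OB=O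
Why: Copper-catalysed enantioselective conjugate borylation should occur only at the β-carbon of the disubstituted enone (the other β-carbon is fully substituted); the chiral diphosphine sets the new stereocentre by catalyst control, and perborate oxidation replaces boron by hydroxyl with retention.

**Step 7**
Reactants: 15 (5S)-5-hydroxy-4,4-dimethyl-3-[(3S)-3-methyl-3-(triethylsilyloxy)pent-4-en-1-yl]cyclohex-2-en-1-one; 16 N,N-dimethylmethyleneiminium iodide (Eschenmoser's salt)
Product: 20 (3S,5S)-5-hydroxy-4,4-dimethyl-2-methylidene-3-[(3S)-3-methyl-3-(triethylsilyloxy)pent-4-en-1-yl]cyclohexan-1-one, via bis-silyl enol ether 17 (not isolated), via Mannich base 18 (not isolated), via methiodide 19 (not isolated)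
Conditions: [1,3-bis(2,6-diisopropylphenyl)imidazol-2-ylidene]CuCl (5 mol %), NaOt-Bu (5 mol %), (EtO)2MeSiH (3 equiv), toluene, 0 °C → rt; then 16, CH2Cl2, rt; then MeI, rt; aq. NaHCO3, THF, rt
Reagents that add atoms: N,N-dimethylmethyleneiminium iodide (16), C=[N+](C)C.[I-]
Why: Copper hydride conjugate reduction should deliver hydride to the β-carbon axially and anti to the (in situ silylated) C5 oxygen, so the side chain ends cis to that oxygen (substrate control), and it gives the silyl enol ether only on the side of the former double bond; Mannich reaction with Eschenmoser's salt, N-methylation and E1cB elimination then place the exocyclic methylene at that α-carbon alone, and the labile alkoxysilyl ether is hydrolysed in the work-up.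

**Step 8**
Reactants: 20 (3S,5S)-5-hydroxy-4,4-dimethyl-2-methylidene-3-[(3S)-3-methyl-3-(triethylsilyloxy)pent-4-en-1-yl]cyclohexan-1-one
Product: 21 (1S,3S,5S)-4,4-dimethyl-6-methylidene-5-[(3S)-3-methyl-3-(triethylsilyloxy)pent-4-en-1-yl]cyclohexane-1,3-diol
Conditions: Me4NBH(OAc)3, MeCN/AcOH (1:1), −30 → 0 °C
Reagents that add atoms: none
Why: In this Evans–Saksena reduction the free hydroxyl binds boron and delivers hydride to the carbonyl carbon from its own face, which should give the 1,3-anti diol with the allylic hydroxyl trans to both the directing hydroxyl and the side chain, without 1,4-reduction of the enone.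

**Step 9**
Reactants: 21 (1S,3S,5S)-4,4-dimethyl-6-methylidene-5-[(3S)-3-methyl-3-(triethylsilyloxy)pent-4-en-1-yl]cyclohexane-1,3-diol
Product: 23 triethyl{[(3S)-5-[(1S,3R,5R)-3,5-dibromo-2,2-dimethyl-6-methylidenecyclohexyl]-3-methylpent-1-en-3-yl]oxy}silane, via monobromide 22 (not isolated)
Conditions: PPh3, CBr4, 2,6-lutidine, CH2Cl2, −20 → 40 °C
Reagents that add atoms: carbon tetrabromide, BrC(Br)(Br)Br
Why: In a double Appel reaction each carbinol is displaced by bromide with inversion (SN2) through its oxyphosphonium salt, first the axial allylic one (giving the equatorial bromide), then the equatorial neopentyl one (giving the axial bromide), which turns the trans-diol into the trans-dibromide of the target while the buffered medium spares the silyl ether.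

**Step 10**
Reactants: 23 triethyl{[(3S)-5-[(1S,3R,5R)-3,5-dibromo-2,2-dimethyl-6-methylidenecyclohexyl]-3-methylpent-1-en-3-yl]oxy}silane
Product: 24 (3S)-5-[(1S,3R,5R)-3,5-dibromo-2,2-dimethyl-6-methylidenecyclohexyl]-3-methylpent-1-en-3-ol (target)
Conditions: HF·pyridine, pyridine, THF, 0 °C → rt
Reagents that add atoms: none
Why: Buffered fluoride cleavage of the tertiary triethylsilyl ether should leave the secondary and allylic bromides and both alkenes untouched, and no stereocentre is involved.

**Compound list**
1 | (S)-(+)-linalool, (3S)-3,7-dimethylocta-1,6-dien-3-ol | C=C[C@@](C)(O)CCC=C(C)C | starting material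
2 | (3S)-3,7-dimethyl-3-(triethylsilyloxy)octa-1,6-diene | C=C[C@@](C)(O[Si](CC)(CC)CC)CCC=C(C)C | intermediate
3 | ozonide, 3,3-dimethyl-5-[(3S)-3-methyl-3-(triethylsilyloxy)pent-4-en-1-yl]-1,2,4-trioxolane (epimers at the ring CH) | C=C[C@@](C)(O[Si](CC)(CC)CC)CCC1OOC(C)(C)O1 | intermediate (not isolated)
4 | (4S)-4-methyl-4-(triethylsilyloxy)hex-5-enal | C=C[C@@](C)(O[Si](CC)(CC)CC)CCC=O | intermediate
5 | 2-methyl-1-(trimethylsilyloxy)prop-1-ene | CC(C)=CO[Si](C)(C)C | starting material
6 | (6S)-2,2,6-trimethyl-6-(triethylsilyloxy)-3-(trimethylsilyloxy)oct-7-enal (both C3 epimers) | C=C[C@@](C)(O[Si](CC)(CC)CC)CCC(O[Si](C)(C)C)C(C)(C)C=O | intermediate (not isolated)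
7 | (6S)-3-hydroxy-2,2,6-trimethyl-6-(triethylsilyloxy)oct-7-enal (both C3 epimers) | C=C[C@@](C)(O[Si](CC)(CC)CC)CCC(O)C(C)(C)C=O | intermediate
8 | (6S)-2,2,6-trimethyl-3-oxo-6-(triethylsilyloxy)oct-7-enal | C=C[C@@](C)(O[Si](CC)(CC)CC)CCC(=O)C(C)(C)C=O | intermediate
9 | dimethyl (2-oxopropyl)phosphonate | CC(=O)CP(=O)(OC)OC | starting material
10 | dimethyl [(9S)-4-hydroxy-5,5,9-trimethyl-2,6-dioxo-9-(triethylsilyloxy)undec-10-en-1-yl]phosphonate (both C4 epimers) | C=C[C@@](C)(O[Si](CC)(CC)CC)CCC(=O)C(C)(C)C(O)CC(=O)CP(=O)(OC)OC | intermediate (not isolated)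
11 | 5-hydroxy-4,4-dimethyl-3-[(3S)-3-methyl-3-(triethylsilyloxy)pent-4-en-1-yl]cyclohex-2-en-1-one (both C5 epimers) | C=C[C@@](C)(O[Si](CC)(CC)CC)CCC1=CC(=O)CC(O)C1(C)C | intermediate (not isolated)
12 | methanesulfonate of 11 (both C5 epimers) | C=C[C@@](C)(O[Si](CC)(CC)CC)CCC1=CC(=O)CC(OS(C)(=O)=O)C1(C)C | intermediate (not isolated)
13 | 4,4-dimethyl-3-[(3S)-3-methyl-3-(triethylsilyloxy)pent-4-en-1-yl]cyclohexa-2,5-dien-1-one | C=C[C@@](C)(O[Si](CC)(CC)CC)CCC1=CC(=O)C=CC1(C)C | intermediate
14 | (5S)-4,4-dimethyl-3-[(3S)-3-methyl-3-(triethylsilyloxy)pent-4-en-1-yl]-5-(4,4,5,5-tetramethyl-1,3,2-dioxaborolan-2-yl)cyclohex-2-en-1-one | C=C[C@@](C)(O[Si](CC)(CC)CC)CCC1=CC(=O)C[C@H](B2OC(C)(C)C(C)(C)O2)C1(C)C | intermediate (not isolated)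
15 | (5S)-5-hydroxy-4,4-dimethyl-3-[(3S)-3-methyl-3-(triethylsilyloxy)pent-4-en-1-yl]cyclohex-2-en-1-one | C=C[C@@](C)(O[Si](CC)(CC)CC)CCC1=CC(=O)C[C@H](O)C1(C)C | intermediate
16 | N,N-dimethylmethyleneiminium iodide (Eschenmoser's salt) | C=[N+](C)C.[I-] | starting material
17 | (3R,5S)-1,5-bis[diethoxy(methyl)silyloxy]-4,4-dimethyl-3-[(3S)-3-methyl-3-(triethylsilyloxy)pent-4-en-1-yl]cyclohex-1-ene (side chain cis to the C5 oxygen) | C=C[C@@](C)(O[Si](CC)(CC)CC)CC[C@@H]1C=C(O[Si](C)(OCC)OCC)C[C@H](O[Si](C)(OCC)OCC)C1(C)C | intermediate (not isolated)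
18 | (3R,5S)-5-[diethoxy(methyl)silyloxy]-2-[(dimethylamino)methyl]-4,4-dimethyl-3-[(3S)-3-methyl-3-(triethylsilyloxy)pent-4-en-1-yl]cyclohexan-1-one (C2 epimers) | C=C[C@@](C)(O[Si](CC)(CC)CC)CC[C@@H]1C(CN(C)C)C(=O)C[C@H](O[Si](C)(OCC)OCC)C1(C)C | intermediate (not isolated)
19 | N-methyl quaternary ammonium iodide of 18 | C=C[C@@](C)(O[Si](CC)(CC)CC)CC[C@@H]1C(C[N+](C)(C)C)C(=O)C[C@H](O[Si](C)(OCC)OCC)C1(C)C.[I-] | intermediate (not isolated)
20 | (3S,5S)-5-hydroxy-4,4-dimethyl-2-methylidene-3-[(3S)-3-methyl-3-(triethylsilyloxy)pent-4-en-1-yl]cyclohexan-1-one | C=C[C@@](C)(O[Si](CC)(CC)CC)CC[C@@H]1C(=C)C(=O)C[C@H](O)C1(C)C | intermediate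
21 | (1S,3S,5S)-4,4-dimethyl-6-methylidene-5-[(3S)-3-methyl-3-(triethylsilyloxy)pent-4-en-1-yl]cyclohexane-1,3-diol | C=C[C@@](C)(O[Si](CC)(CC)CC)CC[C@@H]1C(=C)[C@@H](O)C[C@H](O)C1(C)C | intermediate
22 | triethyl{[(3S)-5-[(1S,3S,5R)-5-bromo-3-hydroxy-2,2-dimethyl-6-methylidenecyclohexyl]-3-methylpent-1-en-3-yl]oxy}silane | C=C[C@@](C)(O[Si](CC)(CC)CC)CC[C@@H]1C(=C)[C@H](Br)C[C@H](O)C1(C)C | intermediate (not isolated)
23 | triethyl{[(3S)-5-[(1S,3R,5R)-3,5-dibromo-2,2-dimethyl-6-methylidenecyclohexyl]-3-methylpent-1-en-3-yl]oxy}silane | C=C[C@@](C)(O[Si](CC)(CC)CC)CC[C@@H]1C(=C)[C@H](Br)C[C@@H](Br)C1(C)C | intermediate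
24 | (3S)-5-[(1S,3R,5R)-3,5-dibromo-2,2-dimethyl-6-methylidenecyclohexyl]-3-methylpent-1-en-3-ol | C=C[C@@](C)(O)CC[C@@H]1C(=C)[C@H](Br)C[C@@H](Br)C1(C)C | target

**Step count and risks**
Total step count: 10. Longest linear sequence: 10 steps (from 1).

Steps most likely to fail:

1. Step 9 (double bromination). What may go wrong: at the equatorial neopentyl carbinol, the ring bond antiperiplanar to the leaving group may migrate (ring contraction) or elimination may win over backside attack; at the allylic carbinol, bromide may enter with allylic transposition. Fallback, from 21 back to 23: only the allylic carbinol is brominated (PPh3, CBr4, one equivalent, −20 °C) and monobromide 22 is isolated. Its remaining hydroxyl is turned with Tf2O and pyridine at −40 °C into the neopentyl triflate F1. This pre-formed sulfonate is displaced with inversion by LiBr in THF/2-butanone at 0 °C → rt to give 23, so the hindered substitution no longer goes through an oxyphosphonium salt at elevated temperature.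

2. Step 5 (annulation). What may go wrong: proton transfer from the ketone α-methylene to the dianion, retro-aldol fragmentation of the β-hydroxy ketone unit while the olefination of the hindered ketone is slow, or intermolecular condensation. Fallback, from 8 back to 13: the cascade is replaced by a protected, stepwise sequence. The dianion aldol is quenched at −78 °C and adduct 10 is isolated. Silylation (TMSCl, imidazole) gives the trimethylsilyl ether F2. Ring closure by intramolecular HWE under weak-base conditions (K2CO3, 18-crown-6, toluene, 60 °C) gives the silyloxy enone F3. Citric acid in MeOH liberates 11, which is mesylated and eliminated (MsCl, Et3N) to 13.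

3. Step 8 (directed reduction). What may go wrong: intramolecular hydride delivery needs a ring conformer with the directing oxygen axial, so it may be slow, and undirected 1,2-attack from the other face would lower facial selectivity. Fallback, from 20 back to 21: Luche reduction (NaBH4, CeCl3·7H2O, MeOH, −78 °C) should give, by axial attack, the all-cis diol F4. Mitsunobu inversion (4-nitrobenzoic acid, PPh3, DIAD, THF) at the allylic carbinol only (the neopentyl carbinol is too hindered to react) gives the 4-nitrobenzoate F5. Methanolysis (K2CO3, MeOH) gives 21.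

**Further compounds**
F1 | step 9 | triethyl{[(3S)-5-[(1S,3S,5R)-5-bromo-2,2-dimethyl-6-methylidene-3-(trifluoromethylsulfonyloxy)cyclohexyl]-3-methylpent-1-en-3-yl]oxy}silane | C=C[C@@](C)(O[Si](CC)(CC)CC)CC[C@@H]1C(=C)[C@H](Br)C[C@H](OS(=O)(=O)C(F)(F)F)C1(C)C
F2 | step 5 | dimethyl [(9S)-5,5,9-trimethyl-2,6-dioxo-9-(triethylsilyloxy)-4-(trimethylsilyloxy)undec-10-en-1-yl]phosphonate (both C4 epimers) | C=C[C@@](C)(O[Si](CC)(CC)CC)CCC(=O)C(C)(C)C(O[Si](C)(C)C)CC(=O)CP(=O)(OC)OC
F3 | step 5 | 4,4-dimethyl-3-[(3S)-3-methyl-3-(triethylsilyloxy)pent-4-en-1-yl]-5-(trimethylsilyloxy)cyclohex-2-en-1-one (both C5 epimers) | C=C[C@@](C)(O[Si](CC)(CC)CC)CCC1=CC(=O)CC(O[Si](C)(C)C)C1(C)C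
F4 | step 8 | (1R,3S,5S)-4,4-dimethyl-6-methylidene-5-[(3S)-3-methyl-3-(triethylsilyloxy)pent-4-en-1-yl]cyclohexane-1,3-diol | C=C[C@@](C)(O[Si](CC)(CC)CC)CC[C@@H]1C(=C)[C@H](O)C[C@H](O)C1(C)C
F5 | step 8 | (1S,3S,5S)-5-hydroxy-4,4-dimethyl-2-methylidene-3-[(3S)-3-methyl-3-(triethylsilyloxy)pent-4-en-1-yl]cyclohexyl 4-nitrobenzoate | C=C[C@@](C)(O[Si](CC)(CC)CC)CC[C@@H]1C(=C)[C@@H](OC(=O)c2ccc(cc2)[N+](=O)[O-])C[C@H](O)C1(C)C
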